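Percent of the solid substrate charged is the unit of the answers below, so we judge a flask by the part of its charge that stands as intermediate.

    starting material → intermediate (k1 = 0.0059 s⁻¹, Ea1 = 97.0 kJ mol⁻¹)
    intermediate ⇌ target (K2 = 1.6, k2 = 0.12 s⁻¹, Ea2 = 90.0 kJ mol⁻¹, ΔH2 = −4.00 kJ mol⁻¹)
    intermediate ⇌ isomer of the product (K3 = 2.4, k3 = 0.061 s⁻¹, Ea3 = 80.0 kJ mol⁻¹, ΔH3 = −21.0 kJ mol⁻¹)
    solid substrate ⇌ starting material, rate k4*(cs4 - [starting material]) while solid is left; crystals form when [starting material] > cs4 (cs4 = 0.21 M, k4 = 0.0033 s⁻¹)
    starting material ⇌ dormant form (K5 = 1.6, k5 = 0.030 s⁻¹, Ea5 = 87.0 kJ mol⁻¹, ΔH5 = −13.0 kJ mol⁻¹)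
    (constants at 60 °C)

the same everywhere: solid substrate 0.25 M; time 30 min
- Friday's: temperature 30 °C
- Wednesday's: temperature 60 °C
- Sunday's: temperature 0 °C

- as a solid, counted per litre of solution: solid substrate
- at 60 °C the constants are as listed, elsewhere as the activation energies and enthalpies make them
- at the start none of the solid substrate is in solution
- what has only dissolved of solid substrate counts as not reacted

1. the flask that comes out highest in amount of intermediate, in percent of the solid substrate charged, or "all alike" when all lie within 1.5 percentage points (Friday's / Wednesday's / Sunday's / all alike)
2. intermediate at the end, in percent of the solid substrate charged, Friday's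
3. intermediate at the end, in percent of the solid substrate charged, Wednesday's
4. intermediate at the end, in percent of the solid substrate charged, Sunday's

Take the pool of intermediate, target and isomer of the product, and reckon from the constants at 60 °C:

f = 1 / (1 + 1.6 + 2.4) = 20.0%

We call f the pool share, the fraction of the pool standing as intermediate once both steps out of the intermediate have relaxed. We now turn the settings one after the other.

Time. In Wednesday's flask those steps relax in 0.0592 min and 0.134 min, far shorter than the run of 30 min. So the pool is shared out as f says (thermodynamic control), and time acts through the amount fed in. In Wednesday's flask starting material and dormant form relax in 0.237 min, also far shorter than the run, so the feed runs on the constant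

k = 0.35 min⁻¹ / (1 + 1.6) = 0.136 min⁻¹

Charge. Once dissolved, the material passes through first-order steps, so in Wednesday's flask the charge acts through the dissolving, which at its fastest needs

0.25 M / (0.0033 s⁻¹ × 0.21 M) = 6.01 min

With no delay, f gives 19.7% intermediate in Wednesday's flask; with that whole delay, 19.2%. We commit to that span.

Temperature. In Sunday's flask, at 0 °C, the constants lower f to 6.29%, but the step to the target runs 1300 times slower than in Wednesday's flask, which stretches its relaxation to at least 74.5 min, longer than the run. So f gives no number for Sunday's flask. The step from the starting material has the higher activation energy, so in Sunday's flask under 0.844% of the dissolved starting material passes it. We expect Wednesday's flask above Sunday's; for Friday's, at 30 °C, we commit to no number, so our reckoning stops short of naming the highest flask.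

The forecast names Wednesday's, with 2.3% (1.9% to 2.8%) for Friday's, 19.5% (19% to 19.8%) for Wednesday's and 0.29% (0.25% to 0.33%) for Sunday's, its ground at 60 °C being “leaving about one fifth of the material as intermediate”.

The simulation gives 19.4% for Wednesday's, above 2.37% for Friday's and 0.289% for Sunday's, so Wednesday's leads and the forecast stands. A change of the pool would overturn its number for Wednesday's flask: with the step to the isomer of the product struck out both ways, that flask reaches 37.2%, higher than the top of the forecast's range. Wednesday's flask ends with 1.21% starting material and 2.17% dormant form, and f on the remainder gives 19.3%; without that step the share on the same remainder gives 37.2%.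

Wednesday's flask read at 8.0 min holds 19.8% starting material and 34.7% dormant form, so f gives 9.10% intermediate. The computed flask gives 9.67%.

(The numbers are assumed; what happens was integrated by code.)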